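Locants: C1 = benzylic CH2 on the resorcinol ring (ring A), C2 = acetoxy carbon, C3–C7 = methylene chain, C8 = ketone, C9–C13 = pentyl.
Retrosynthesis: the two phenolic O–benzyl bonds of a protected target are cut first. C2–C3 and the O–acetyl bond at C2 are then cut together, giving an arylacetaldehyde, acetyl bromide, undec-1-en-6-one and a hydrosilane. C8–C9 of the olefinic ketone is cut last (hex-5-enenitrile + pentylmagnesium bromide).
Enabling feature: C2 is an O-acylated carbinol carbon, that is, an aldehyde carbon plus an acyl halide. The derived 1-bromoalkyl acetate gives a C2 radical stabilised by the ester oxygen, and its acetyl C=O can bind nickel. The unbranched C3–C7 chain lets C3=C4 be a terminal olefin, and the C8 ketone and ring A stay remote spectators.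
Forward: C8–C9 is made first in a side branch, and ring A is bought, protected and brought to the aldehyde level. C2–C3, the C2 stereocentre and the acetate then arise together in one four-component nickel hydride coupling, and hydrogenolysis ends the route. No ring is formed.
Stereochemistry: the only stereocentre, (R)-C2, comes from the chiral bis(oxazoline) ligand on nickel in an enantioconvergent coupling of the racemic bromide.

Key step: step 4

Assumption: the sense of induction of the nickel/bis(oxazoline) catalyst on 9 is to be fixed by one pilot run (saponification of a sample of 10, then Mosher ester analysis). L* below denotes whichever enantiomer of the commercial ligand 2,2'-(propane-2,2-diyl)bis(4-phenyl-4,5-dihydrooxazole) delivers (R)-10.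

Step 1
Reactants: 1 hex-5-enenitrile; 2 pentylmagnesium bromide
Product: 4 undec-1-en-6-one, via bromomagnesium ketimine 3 (not isolated)
Conditions: 2 (1.2 equiv), Et2O, 0 °C → reflux; then 2 M aq. HCl, 0 °C → rt
Reagents that add atoms: water, O
Why: Grignard addition to a nitrile stops at the N-magnesio ketimine 3, which takes up no second equivalent and is hydrolysed to the ketone on acidic work-up, while the isolated terminal olefin is inert in both stages.

Step 2
Reactants: 5 methyl 2-(3,5-dihydroxyphenyl)acetate
Product: 6 methyl 2-[3,5-bis(benzyloxy)phenyl]acetate
Conditions: BnBr (2.2 equiv), K2CO3 (2.5 equiv), acetone, reflux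
Reagents that add atoms: benzyl bromide, BrCc1ccccc1
Why: In this Williamson ether synthesis K2CO3 deprotonates only the phenols, and the benzyl ethers are inert to acyl bromide, hydrosilane and nickel hydride and leave later under neutral hydrogenolysis that spares acetate and ketone.

Step 3
Reactants: 6 methyl 2-[3,5-bis(benzyloxy)phenyl]acetate
Product: 8 2-[3,5-bis(benzyloxy)phenyl]acetaldehyde, via aluminium hemiacetal 7 (not isolated)
Conditions: i-Bu2AlH (1.05 equiv), CH2Cl2, −78 °C; then aq. potassium sodium tartrate, −78 °C → rt; used at once
Reagents that add atoms: none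
Why: In this partial ester reduction with i-Bu2AlH the tetrahedral aluminium hemiacetal 7 persists at −78 °C until the aqueous quench, so the enolisable aldehyde is released only when no hydride is left.

Step 4
Reactants: 8 2-[3,5-bis(benzyloxy)phenyl]acetaldehyde; 4 undec-1-en-6-one
Product: 10 (R)-1-[3,5-bis(benzyloxy)phenyl]-8-oxotridecan-2-yl acetate, via racemic 1-bromoalkyl acetate 9 (not isolated)
Conditions: 8 (1.5 equiv), AcBr (1.5 equiv), i-Pr2O, 0 °C → rt; then, same flask, 4 (1.0 equiv), NiBr2·diglyme (10 mol %), L* (12 mol %), (EtO)3SiH (2 equiv), K3PO4·H2O (2.5 equiv), rt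
Reagents that add atoms: acetyl bromide, CC(=O)Br
Why: Acetyl bromide adds across the C=O of 8 (acyl halide–aldehyde addition) to give racemic 9, so the aldehyde oxygen becomes the ester oxygen of the target. A ligated nickel hydride, formed from NiBr2·diglyme, (EtO)3SiH and K3PO4·H2O, adds to the terminal olefin of 4 in the anti-Markovnikov sense to give a primary alkylnickel; monovalent nickel abstracts bromine from 9 to give the planar C2 radical stabilised by the ester oxygen, and capture of this radical followed by reductive elimination from trivalent nickel forms C2–C3. The closest known reaction type is the nickel-hydride-catalysed enantioconvergent hydroalkylation of terminal olefins with racemic 1-bromoalkyl carboxylates, including its one-pot form from aldehyde, acyl bromide, olefin and hydrosilane; no ring is closed. The C2 stereocentre is controlled by the chiral bis(oxazoline) on nickel: both enantiomers of 9 converge on the same radical, and the acetyl C=O, which can bind nickel, sets the acyloxy group apart from the CH2Ar group in the bond-forming event, so the similar size of the two carbon chains at C2 does not matter. The step needs linear regiochemistry (secured by the unhindered monosubstituted olefin and a ligand that does not promote chain walking), chemoselectivity over the C8 ketone, the benzyl ethers and the ester (secured by the mild silane/phosphate system at rt and the weak C–Br bond next to oxygen), and cross- over homo-coupling (secured because the two partners enter by different elementary steps, hydrometalation and halogen abstraction).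

Step 5
Reactants: 10 (R)-1-[3,5-bis(benzyloxy)phenyl]-8-oxotridecan-2-yl acetate
Product: 11 (R)-1-(3,5-dihydroxyphenyl)-8-oxotridecan-2-yl acetate
Conditions: H2 (1 atm), Pd/C (10 wt %), EtOAc, rt
Reagents that add atoms: none
Why: Catalytic hydrogenolysis cleaves the two aryl O–CH2Ph bonds under neutral conditions, whereas the dialkyl ketone, the ester and the homobenzylic (not benzylic) C2–O bond are untouched, so the C2 configuration is retained.

Compound list
1 | hex-5-enenitrile | C=CCCCC#N | starting material
2 | pentylmagnesium bromide | CCCCC[Mg]Br | starting material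
3 | bromomagnesium salt of undec-1-en-6-imine | C=CCCCC(CCCCC)=N[Mg]Br | intermediate
4 | undec-1-en-6-one | C=CCCCC(=O)CCCCC | intermediate
5 | methyl 2-(3,5-dihydroxyphenyl)acetate | COC(=O)Cc1cc(O)cc(O)c1 | starting material
6 | methyl 2-[3,5-bis(benzyloxy)phenyl]acetate | COC(=O)Cc1cc(OCc2ccccc2)cc(OCc2ccccc2)c1 | intermediate
7 | diisobutylaluminium hemiacetal of 6 (O-aluminated 1-methoxy-2-arylethanol) | COC(Cc1cc(OCc2ccccc2)cc(OCc2ccccc2)c1)O[Al](CC(C)C)CC(C)C | intermediate
8 | 2-[3,5-bis(benzyloxy)phenyl]acetaldehyde | O=CCc1cc(OCc2ccccc2)cc(OCc2ccccc2)c1 | intermediate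
9 | racemic 1-bromo-2-[3,5-bis(benzyloxy)phenyl]ethyl acetate | CC(=O)OC(Br)Cc1cc(OCc2ccccc2)cc(OCc2ccccc2)c1 | intermediate
10 | (R)-1-[3,5-bis(benzyloxy)phenyl]-8-oxotridecan-2-yl acetate | CCCCCC(=O)CCCCC[C@H](Cc1cc(OCc2ccccc2)cc(OCc2ccccc2)c1)OC(C)=O | intermediate
11 | (R)-1-(3,5-dihydroxyphenyl)-8-oxotridecan-2-yl acetate | CCCCCC(=O)CCCCC[C@H](Cc1cc(O)cc(O)c1)OC(C)=O | target

Total step count: 5. Longest linear sequence: 4 (steps 2, 3, 4, 5).

Steps most likely to fail

Step 4. Several processes could erode yield or enantiopurity:
- base-induced loss of HBr from the bromo acetate toward conjugation with ring A before nickel engages it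
- premature hydrodebromination by the nickel hydride
- slow silane reduction of the ketone
- weak facial discrimination with the small acetyl group

The fallback sets out from 8 and 4 and comes back at 10.
- Vinylmagnesium bromide is added to 8 (THF, −78 °C) to give racemic 1-[3,5-bis(benzyloxy)phenyl]but-3-en-2-ol F1.
- Lipase-catalysed kinetic resolution follows (Candida antarctica lipase B, vinyl acetate, hexane/t-BuOMe, rt). It should acetylate the enantiomer that places the small vinyl group in the medium pocket and the arylmethyl group in the large pocket. This gives (S)-1-[3,5-bis(benzyloxy)phenyl]but-3-en-2-yl acetate F2. F2 has the same spatial arrangement as (R)-10, and the descriptor changes only because vinyl outranks CH2Ar.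
- Olefin cross-metathesis of F2 with an excess of 4 (second-generation Grubbs catalyst, CH2Cl2, reflux) gives (2S,3E)-1-[3,5-bis(benzyloxy)phenyl]-8-oxotridec-3-en-2-yl acetate F3.
- Homogeneous hydrogenation (H2, RhCl(PPh3)3, benzene/EtOH, rt) spares the benzyl ethers and the allylic C–O bond and gives 10.

Step 3. Over-reduction may occur through early collapse of the tetrahedral intermediate, and the arylacetaldehyde may self-condense or oxidise in air during aqueous work-up. The fallback sets out from 6 and comes back at 8. The ester is reduced fully with LiAlH4 (THF, 0 °C) to 2-[3,5-bis(benzyloxy)phenyl]ethanol F4, a storable compound. F4 is oxidised just before use with Dess–Martin periodinane (NaHCO3, CH2Cl2, 0 °C → rt), followed by non-aqueous filtration, to give 8.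

Step 1. The Grignard reagent may deprotonate the nitrile at its α-carbon instead of adding, which leads to recovered nitrile and self-condensation. The fallback sets out from 1 and 2 and comes back at 4. The nitrile is reduced with i-Bu2AlH (CH2Cl2, −78 °C; then aq. HCl) to hex-5-enal F5. Addition of 2 (Et2O, 0 °C) gives racemic undec-1-en-6-ol F6, and oxidation with Dess–Martin periodinane (CH2Cl2, rt) gives 4.

Further compounds
F1 | step 4 | racemic 1-[3,5-bis(benzyloxy)phenyl]but-3-en-2-ol | C=CC(O)Cc1cc(OCc2ccccc2)cc(OCc2ccccc2)c1
F2 | step 4 | (S)-1-[3,5-bis(benzyloxy)phenyl]but-3-en-2-yl acetate | C=C[C@H](Cc1cc(OCc2ccccc2)cc(OCc2ccccc2)c1)OC(C)=O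
F3 | step 4 | (2S,3E)-1-[3,5-bis(benzyloxy)phenyl]-8-oxotridec-3-en-2-yl acetate | CCCCCC(=O)CCC/C=C/[C@H](Cc1cc(OCc2ccccc2)cc(OCc2ccccc2)c1)OC(C)=O
F4 | step 3 | 2-[3,5-bis(benzyloxy)phenyl]ethanol | OCCc1cc(OCc2ccccc2)cc(OCc2ccccc2)c1
F5 | step 1 | hex-5-enal | C=CCCCC=O
F6 | step 1 | racemic undec-1-en-6-ol | C=CCCCC(O)CCCCC
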